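The cyclobutane hides a mirror plane: C1 and C2 carry cis carboxyl groups (acid and methyl ester), while C3 and C4 are fully substituted, each with a methyl and a 2-pyranone ring. Everything rests on closing the four-membered ring at C3–C4. The precursor is the open-chain symmetric anhydride of (E)-3-(pyranonyl)but-2-enoic acid, whose anhydride oxygen serves as tether. Sensitised irradiation first joins C1 to C2 in a five-membered anhydride ring; the 1,4-diradical, stabilised by the two pyranone rings, then collapses at C3–C4. One operation should give the meso bicyclic anhydride with all four stereocentres; alkaloid-mediated methanolysis then sets the absolute configuration.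

Key step: step 8

Remarks: Pyr = 4-methoxy-3-methyl-2-oxo-2H-pyran-6-yl. Cyclobutane numbering: C1 (CO2H), C2 (CO2Me), C3 (next to C2), C4 (next to C1). Compounds 1 and 6 are taken as commercial.
Assumption: the sense of the alkaloid-mediated methanolysis in step 9 is taken from the empirical model for cis-fused bicyclic meso anhydrides, by which quinidine should deliver 12; the pseudo-enantiomer quinine would give the mirror image.

Step 1
Reactants: 1 4-hydroxy-3,6-dimethyl-2H-pyran-2-one
Product: 2 4-methoxy-3,6-dimethyl-2H-pyran-2-one
Conditions: Me2SO4, K2CO3, acetone, reflux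
Reagents that add atoms: dimethyl sulfate COS(=O)(=O)OC
Why: Williamson-type O-methylation of the acidic 4-hydroxy group (a vinylogous carboxylic acid); with K2CO3 and dimethyl sulfate in acetone the 4-methoxy-2-pyranone should dominate over the isomeric 2-methoxy-4-pyranone.

Step 2
Reactants: 2 4-methoxy-3,6-dimethyl-2H-pyran-2-one
Product: 3 4-methoxy-5-methyl-6-oxo-6H-pyran-2-carbaldehyde
Conditions: SeO2, 1,4-dioxane, 160 °C (sealed tube)
Reagents that add atoms: selenium dioxide O=[Se]=O
Why: Riley oxidation should take only the C6 methyl, the one vinylogously activated by the ring carbonyl (ene reaction then [2,3]-shift), while the C3 methyl is not enolisable.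

Step 3
Reactants: 3 4-methoxy-5-methyl-6-oxo-6H-pyran-2-carbaldehyde
Product: 4 rac-6-(1-hydroxyethyl)-4-methoxy-3-methyl-2H-pyran-2-one
Conditions: MeMgBr, THF, −78 °C; then 1 M HCl
Reagents that add atoms: methylmagnesium bromide C[Mg]Br
Why: Grignard addition to the aldehyde, which at −78 °C is far more electrophilic than the vinylogous carbonate of the ring; the new carbinol centre is racemic and is removed in step 4.

Step 4
Reactants: 4 rac-6-(1-hydroxyethyl)-4-methoxy-3-methyl-2H-pyran-2-one
Product: 5 6-acetyl-4-methoxy-3-methyl-2H-pyran-2-one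
Conditions: Dess–Martin periodinane, CH2Cl2, rt
Reagents that add atoms: none
Why: Dess–Martin oxidation of the secondary alcohol under neutral conditions that leave the pyranone untouched.

Step 5
Reactants: 5 6-acetyl-4-methoxy-3-methyl-2H-pyran-2-one; 6 tert-butyl 2-(diethoxyphosphoryl)acetate
Product: 7 tert-butyl (E)-3-(Pyr)but-2-enoate
Conditions: NaH, THF, 0 °C to rt
Reagents that add atoms: none
Why: Horner–Wadsworth–Emmons olefination of an activated heteroaryl methyl ketone; the E isomer (pyranone trans to the ester) should prevail because the larger pyranone avoids the ester in the oxaphosphetane, and any Z isomer is removed by chromatography.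

Step 6
Reactants: 7 tert-butyl (E)-3-(Pyr)but-2-enoate
Product: 8 (E)-3-(Pyr)but-2-enoic acid
Conditions: TFA, CH2Cl2, rt
Reagents that add atoms: none
Why: Acidolysis of the tert-butyl ester (loss of 2-methylpropene by an E1 path), to which the pyranone, its enol ether and the enoate are inert.

Step 7
Reactants: 8 (E)-3-(Pyr)but-2-enoic acid (two equivalents)
Product: 9 (E,E)-3-(Pyr)but-2-enoic anhydride
Conditions: DCC (0.5 equiv), CH2Cl2, 0 °C to rt; filtration
Reagents that add atoms: none
Why: Carbodiimide dehydration: with half an equivalent of DCC the O-acylisourea is acylated by the second carboxylic acid to give the symmetric anhydride, and no base or nucleophile that could open the pyranone is present.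

Step 8
Reactants: 9 (E,E)-3-(Pyr)but-2-enoic anhydride
Product: 11 meso-(1R,5S,6R,7S)-6,7-dimethyl-6,7-bis(Pyr)-3-oxabicyclo[3.2.0]heptane-2,4-dione (cis-fused; both Pyr exo; both methyls endo), via cis-anhydride 1,4-diradical 10 (not isolated)
Conditions: [Ir(dF(CF3)ppy)2(dtbbpy)]PF6 (1 mol %), 450 nm LEDs, dry degassed CH2Cl2 (5 mM), rt
Reagents that add atoms: none
Why: The excited iridium complex passes triplet energy to one pyranonyl-enoate arm of 9, whose extended chromophore should lie below the sensitiser triplet while the isolated pyranone of 11 lies above it, so the product should not be re-excited; the triplet attacks the second enoate α-carbon to α-carbon (5-exo, rule of five), which closes the five-membered anhydride ring and leaves diradical 10 with both radical centres tertiary and delocalised into a pyranone ring. After intersystem crossing, 10 collapses by 1,4-diradical recombination between these two carbons, which closes the cyclobutane at the bond joining the two fully substituted ring carbons. The closest known reaction type is the sensitised intramolecular [2+2] photocycloaddition of 1,6-dienes to bicyclo[3.2.0]heptanes, as with diacylimide-tethered and diol-tethered cinnamoyl pairs. The two CH stereocentres are set cis by the ring fusion, since only the cis diradical can close while the trans one reverts to 9; at each quaternary centre the larger planar pyranone should end on the convex (exo) face and the methyl on the concave face, whatever the alkene geometry, because the triplet path is stereoconvergent. The step needs straight over crossed regiochemistry, secured by the three-atom tether and by the better-stabilised diradical; intramolecular over intermolecular reaction, secured by the 5 mM dilution; and exo,exo over exo,endo closure, which is the least certain point.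

Step 9
Reactants: 11 meso-(1R,5S,6R,7S)-6,7-dimethyl-6,7-bis(Pyr)-3-oxabicyclo[3.2.0]heptane-2,4-dione
Product: 12 (1S,2R,3S,4R)-2-(methoxycarbonyl)-3,4-dimethyl-3,4-bis(Pyr)cyclobutane-1-carboxylic acid
Conditions: quinidine (1.1 equiv), MeOH (3 equiv), toluene, −55 °C; then 1 M HCl
Reagents that add atoms: methanol CO
Why: Cinchona-alkaloid-mediated desymmetrising methanolysis of a meso cyclic anhydride: the quinuclidine nitrogen should deliver methanol to one of the two enantiotopic carbonyls, which turns the mirror-symmetric core with its four fixed stereocentres into the single (1S,2R,3S,4R) hemiester.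

Compound list
1 | 4-hydroxy-3,6-dimethyl-2H-pyran-2-one | Cc1cc(O)c(C)c(=O)o1 | starting material
2 | 4-methoxy-3,6-dimethyl-2H-pyran-2-one | COc1cc(C)oc(=O)c1C | intermediate
3 | 4-methoxy-5-methyl-6-oxo-6H-pyran-2-carbaldehyde | COc1cc(C=O)oc(=O)c1C | intermediate
4 | rac-6-(1-hydroxyethyl)-4-methoxy-3-methyl-2H-pyran-2-one | COc1cc(C(C)O)oc(=O)c1C | intermediate
5 | 6-acetyl-4-methoxy-3-methyl-2H-pyran-2-one | COc1cc(C(C)=O)oc(=O)c1C | intermediate
6 | tert-butyl 2-(diethoxyphosphoryl)acetate | CCOP(=O)(OCC)CC(=O)OC(C)(C)C | starting material
7 | tert-butyl (E)-3-(4-methoxy-3-methyl-2-oxo-2H-pyran-6-yl)but-2-enoate | COc1cc(/C(C)=C/C(=O)OC(C)(C)C)oc(=O)c1C | intermediate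
8 | (E)-3-(4-methoxy-3-methyl-2-oxo-2H-pyran-6-yl)but-2-enoic acid | COc1cc(/C(C)=C/C(=O)O)oc(=O)c1C | intermediate
9 | (E,E)-3-(4-methoxy-3-methyl-2-oxo-2H-pyran-6-yl)but-2-enoic anhydride | COc1cc(/C(C)=C/C(=O)OC(=O)/C=C(\C)c2cc(OC)c(C)c(=O)o2)oc(=O)c1C | intermediate
10 | meso-cis-3,4-bis[1-(4-methoxy-3-methyl-2-oxo-2H-pyran-6-yl)ethan-1-yl]oxolane-2,5-dione 1,4-diradical | O=C1OC(=O)[C@H]([C](C)c2cc(OC)c(C)c(=O)o2)[C@@H]1[C](C)c1cc(OC)c(C)c(=O)o1 | intermediate
11 | meso-(1R,5S,6R,7S)-6,7-dimethyl-6,7-bis(4-methoxy-3-methyl-2-oxo-2H-pyran-6-yl)-3-oxabicyclo[3.2.0]heptane-2,4-dione (pyranones exo, methyls endo) | O=C1OC(=O)[C@H]2[C@@H]1[C@](C)(c3cc(OC)c(C)c(=O)o3)[C@]2(C)c3cc(OC)c(C)c(=O)o3 | intermediate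
12 | (1S,2R,3S,4R)-2-(methoxycarbonyl)-3,4-bis(4-methoxy-3-methyl-2-oxo-2H-pyran-6-yl)-3,4-dimethylcyclobutane-1-carboxylic acid | COC(=O)[C@@H]1[C@H](C(=O)O)[C@@](C)(c2cc(OC)c(C)c(=O)o2)[C@@]1(C)c1cc(OC)c(C)c(=O)o1 | target

Total step count: 9. Longest linear sequence: 9 steps (1 to 12; 6 enters at step 5).

Steps most likely to fail

Step 8. Two processes threaten it. The long-lived 1,4-diradical may rotate about its ring-to-radical bonds before closure, so that a pyranone ends on the concave face. Or the excited state may decay only by E/Z isomerisation, because the anhydride conformer with both carbonyl oxygens turned outward is too thinly populated. The fallback sets out from acid 8 and uses a rigid covalent template with a topochemical, non-diradical cycloaddition. Double esterification of naphthalene-1,8-diol with two equivalents of 8 (DCC, DMAP cat., CH2Cl2) should give naphthalene-1,8-diyl bis[(E)-3-(Pyr)but-2-enoate] F1, whose peri oxygens hold the two enoates stacked head-to-head. Irradiation of crystalline F1 at 365 nm should give the syn head-to-head cyclobutane, the naphthalene-1,8-diyl cyclobutane-1,2-dicarboxylate F2, with the alkene geometry retained. Cleavage of the two labile aryl esters (LiOH, 2.2 equiv, THF/H2O, 0 °C, then HCl) should give the meso 3,4-dimethyl-3,4-bis(Pyr)cyclobutane-1,2-dicarboxylic acid F3. Dehydration with acetic anhydride returns to the route at 11.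

Step 9. Discrimination of the enantiotopic carbonyls may be weak or of the opposite sense, because the anhydride is flanked by two quaternary carbons unlike the model substrates. The fallback sets out from 11 and does not depend on the sense of induction. Unselective methanolysis (MeOH, Et3N cat., CH2Cl2, rt) should give the racemic hemiester, that is 12 together with its enantiomer, the (1R,2S,3R,4S) hemiester F4. Classical resolution by crystallisation with 1-phenylethylamine as a single enantiomer (the one whose salt of 12 is the less soluble) should give the 1-phenylethylammonium salt of 12 F5. Acidification with 1 M HCl returns to the route at 12.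

Step 5. The basic phosphonate anion may enolise the methyl ketone or attack the pyranone, and E/Z control in ketone olefination may be poor. The fallback sets out from ketone 5 and forms the bond with a non-basic nucleophile. Reformatsky addition of the zinc enolate made from tert-butyl bromoacetate and Zn (THF, reflux; then 1 M HCl) should give rac-tert-butyl 3-hydroxy-3-(Pyr)butanoate F6. Dehydration with Burgess reagent (toluene, 60 °C), followed by equilibration of the alkene isomers with catalytic DBU towards the conjugated E enoate, returns to the route at 7.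

Further compounds
F1 | step 8 | naphthalene-1,8-diyl bis[(E)-3-(4-methoxy-3-methyl-2-oxo-2H-pyran-6-yl)but-2-enoate] | O=C(/C=C(\C)c1cc(OC)c(C)c(=O)o1)Oc1cccc2cccc(OC(=O)/C=C(\C)c3cc(OC)c(C)c(=O)o3)c12
F2 | step 8 | naphthalene-1,8-diyl meso-3,4-dimethyl-3,4-bis(4-methoxy-3-methyl-2-oxo-2H-pyran-6-yl)cyclobutane-1,2-dicarboxylate (carboxyls cis, pyranones cis to each other and trans to the carboxyls) | O=C1Oc2cccc3cccc(c23)OC(=O)[C@H]4[C@@H]1[C@](C)(c5cc(OC)c(C)c(=O)o5)[C@]4(C)c5cc(OC)c(C)c(=O)o5
F3 | step 8 | meso-3,4-dimethyl-3,4-bis(4-methoxy-3-methyl-2-oxo-2H-pyran-6-yl)cyclobutane-1,2-dicarboxylic acid | OC(=O)[C@H]1[C@@H](C(=O)O)[C@](C)(c2cc(OC)c(C)c(=O)o2)[C@]1(C)c1cc(OC)c(C)c(=O)o1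
F4 | step 9 | (1R,2S,3R,4S)-2-(methoxycarbonyl)-3,4-bis(4-methoxy-3-methyl-2-oxo-2H-pyran-6-yl)-3,4-dimethylcyclobutane-1-carboxylic acid (enantiomer of 12) | COC(=O)[C@H]1[C@@H](C(=O)O)[C@](C)(c2cc(OC)c(C)c(=O)o2)[C@]1(C)c1cc(OC)c(C)c(=O)o1
F5 | step 9 | 1-phenylethylammonium salt of 12 (configuration of the amine not encoded in the SMILES) | COC(=O)[C@@H]1[C@H](C(=O)[O-])[C@@](C)(c2cc(OC)c(C)c(=O)o2)[C@@]1(C)c1cc(OC)c(C)c(=O)o1.CC([NH3+])c1ccccc1
F6 | step 5 | rac-tert-butyl 3-hydroxy-3-(4-methoxy-3-methyl-2-oxo-2H-pyran-6-yl)butanoate | COc1cc(C(C)(O)CC(=O)OC(C)(C)C)oc(=O)c1C
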